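Readings and results are calculated on assumed constants, and the scatter is random.

Hold two flasks at the same conversion: substrate is then equal, and the step is substrate + enzyme, so their rates of making product stand in the ratio of their free enzyme.

| setting | violet | grey | flask |
|---|---|---|---|
| substrate | 0.15 M | 0.15 M | 0.15 M |
| enzyme | 15 µM | 22 µM | 15 µM |
| added ligand | 8.2 µM | 8.2 µM | 8.2 µM |
| remark | the very flask that is asked about, followed so far | run made earlier |  |

| run | time / s | product / % |
|---|---|---|
| violet | 10.0 | 30.6 |
| violet | 15.0 | 38.8 |
| violet | 20.0 | 45.4 |
| violet | 25.0 | 45.3 |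
| grey | 10.0 | 41.5 |
| grey | 15.0 | 49.0 |
| grey | 25.0 | 56.0 |
| grey | 40.0 | 62.5 |
| grey | 60.0 | 65.6 |
| grey | 80.0 | 71.1 |

(readings scatter by 1 percentage point)

- factor on the rate of making product when 10 % of the substrate are converted if enzyme is charged twice over
- factor on the rate when 10 % of the substrate are converted if enzyme is charged at 3.0 µM instead

- the numbers in the tables scatter by 1 percentage point (one standard deviation)
- steps thought possible: substrate + enzyme -> product + enzyme; enzyme + added ligand <-> idle complex; 2 enzyme -> spent catalyst

Find when the violet flask reaches the mark. Scale its first reading as a first-order curve and you get 2.88 s, earlier than that reading. Treat spent catalyst as a small correction there and set it aside.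

Now bound the free enzyme. If added ligand binds nothing, free enzyme equals the charge. If it binds fully, free enzyme falls to the floor F, the charge minus the added ligand. In the violet flask:

F = 6.80 µM

This brackets both factors:

dbl: from 2 to 3.21

ratio: from zero to 0.200

Try to tighten this with the two runs, and stop there: the first readings stand at 10.0 s, later than my estimate of the mark, and a ratio of conversions that late is not a ratio of free enzyme unless the curves are first order with no enzyme lost. So my bracket stays.

The forecast gives 2.5 and 0.12, inside both brackets, on the ground that “The rate at equal substrate scales with free enzyme”.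

The flask gives 2.57 and 0.109.

    substrate + enzyme → product + enzyme, rate k1*[substrate]^3*[enzyme]/(1 + ([substrate]/Kh1)^3) (0.173 M, k = 4.01 × 10⁵ L³ mol⁻³ s⁻¹)
    enzyme + added ligand ⇌ idle complex, settled at all times (K = 3.60 × 10⁵ L mol⁻¹)
    2 enzyme → spent catalyst (k = 1240 L mol⁻¹ s⁻¹)

At 3.0 µM, 30.6 % of the catalyst is enzyme at the mark, which is 0.918 µM. Divide this by 0.109: the violet flask holds 8.41 µM of free enzyme, above F by 1.61 µM. At 3.0 µM the same subtraction gives −5.20 µM, a floor below zero, and free enzyme stands at 0.918 µM.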